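Start with a subtraction, since it tells you whether the midnight flask deserves another hour. Here are the flasks, the readings and the choice to be made.

the same everywhere: temperature 60 °C
- midnight: starting material 0.10 M; partner 0.20 M; the very flask that is asked about, followed so far
- dusk: starting material 0.15 M; partner 0.20 M; run made earlier
- flask: starting material 0.10 M; partner 0.200 M; time 2.0 h

| run | time / min | target / % | starting material / % |
|---|---|---|---|
| midnight | 5.00 | 0 | 58.9 |
| midnight | 15.0 | 22.9 | 21.2 |
| midnight | 25.0 | 40.9 | 7.7 |
| midnight | 40.0 | 54.1 | 1.4 |
| midnight | 60.0 | 58.6 | 1.7 |
| midnight | 80.0 | 59.5 | 1.1 |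
| dusk | 0.833 | 0 | 90.0 |
| dusk | 1.50 | 0 | 87.9 |
| dusk | 2.50 | 0 | 76.9 |
| dusk | 3.00 | 1.7 | 72.6 |
| dusk | 4.00 | 1.3 | 66.0 |
| dusk | 5.00 | 3.4 | 60.7 |

(each reading ± 1 percentage point)

- larch: at 2.0 h raise the temperature by 20 K, then wait 1.0 h
- birch: at 2.0 h take out 90% of the target then present, then wait 1.0 h
- elm: change nothing and wait 1.0 h more
- oak: at 2.0 h add partner, 50.0% of the amount charged, then wait 1.0 h

- target taken out counts as made
- the numbers in the tables scatter with a standard deviation of 1 percentage point
- candidate steps: starting material -> intermediate A; starting material -> intermediate B; intermediate A <-> intermediate C; intermediate A <-> intermediate D; partner + intermediate B <-> intermediate E; intermediate C -> target; starting material -> decomposition product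
- the earlier runs do not show what temperature does; that part of a forecast is a guess
- additions bring no volume worth counting

* target, in percent of the starting material first charged, at 2.0 h
* what to do for the largest gain in target; "none" if nothing gains more than 2 percentage points (larch / birch / elm / oak / none)
* target present, with what was taken out counted in, in percent of the starting material first charged, after larch
* target present, with what was taken out counted in, in percent of the starting material first charged, after elm

Take the last midnight reading, at 80.0 min: target 59.5%, starting material 1.1%. Subtract both from the charge and call the remainder, 39.4%, the hidden share: material that has left the starting material without arriving as target, the run's mass-balance gap.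

Now fix the early end. In the midnight run the starting material falls from 58.9% to 7.7% between 5.00 min and 25.0 min, which reads as a half-life of 6.81 min. The asked time is 17.6 of these half-lives, so count on no fresh feed by then.

Then fix the late end. Target rises 0.9 percentage points from 60.0 min to 80.0 min, less than the 1.4 points scatter of such a difference. Read that as a plateau, and take the mean of the two readings, 59.1%, as my estimate for 2.0 h.

Join the two ends: look for further target in the hidden share, where clearing the margin of 2 points asks for 5.08% of it. Cross out birch, since target forms by a one-way step and taking it out pulls nothing forward. Cross out oak, since partner meets intermediate B and the candidate steps lead from there to intermediate E, not to target. Elm offers the creep just measured. Choose larch: the runs show nothing about temperature, so this is a guess, but a guess that needs little.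

The forecast gives 60% at 2.0 h, 60.3% after elm and 60.5% after larch, and its choice is none. Its ground: “Only a slow release from a D reservoir could add more.” Its figure for 2.0 h stands close to my plateau, but we part on the choice: I take larch.

The flask gives 60.7% at 2.0 h, and the best step is larch, which reaches 68.1%, a gain of 7.4 points against 0.8 points for elm, which reaches 61.5%.

    starting material → intermediate A (k = 0.00140 /s, Ea = 104 kJ/mol)
    starting material → intermediate B (k = 3.30 × 10⁻⁴ /s, Ea = 103 kJ/mol)
    intermediate A ⇌ intermediate C (K = 1.30, k = 0.00270 /s, Ea = 101 kJ/mol, ΔH = −35.0 kJ/mol)
    intermediate A ⇌ intermediate D (K = 39.0, k = 5.90 × 10⁻⁴ /s, Ea = 107 kJ/mol, ΔH = −21.0 kJ/mol)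
    partner + intermediate B ⇌ intermediate E (K = 7.30 /M, k = 0.00920 /M/s, Ea = 60.0 kJ/mol, ΔH = −23.0 kJ/mol)
    intermediate C → target (k = 0.00320 /s, Ea = 96.0 kJ/mol)
    starting material → decomposition product (k = 3.70 × 10⁻⁷ /s, Ea = 119 kJ/mol)
    (constants at 60 °C)

In the asked flask at 120 min intermediate D holds 20.0% of the charge. The hidden share of that flask at that time is 39.3%, and the gain after larch equals 18.7% of it. In the flask kept at 35 °C the hidden share at 120 min is 39.9%, of which intermediate D holds 2.55%.

(The numbers in the tables were generated by integration for an exercise.)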